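**Retrosynthetic overview**
1. Target ⇒ its C5/C6 acetonide ⇒ C4‑OH ⇒ C4‑OTBS. The acetate goes onto C4 only while the C5,C6‑diol is masked.
2. C5‑OH/C6‑OH ⇒ syn‑dihydroxylation of an (E)‑5‑pentadecylidene‑4‑silyloxycyclopent‑2‑enone, anti to C4‑OTBS. C4 controls C5, and the E geometry relays this to C6.
3. C5=C6 ⇒ α′‑aldol/E1cB condensation of (S)‑4‑(TBSO)cyclopent‑2‑enone with pentadecanal (from 1‑pentadecanol).
4. (S)‑Enone ⇒ (1R,4S)‑4‑hydroxycyclopent‑2‑enyl acetate ⇒ lipase desymmetrisation of meso cis‑3,5‑diacetoxycyclopentene, the source of all absolute stereochemistry.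
5. Rings: the carbocycle is present from the start and is never opened. The only ring formed is the temporary dioxolane (step 9), which is opened again in step 12.

Assumption: 1 and 6 are catalogue chemicals. Locants in the descriptions follow the target: C1 = ring C=O, C2=C3, C4 = CH–O, C5 = quaternary carbinol, C6 = side‑chain carbinol.

**Step 1**
Reactants: 1 cis‑cyclopent‑2‑ene‑1,4‑diyl diacetate (cis‑3,5‑diacetoxycyclopentene; meso, achiral)
Product: 2 (1R,4S)‑4‑hydroxycyclopent‑2‑en‑1‑yl acetate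
Conditions: lipase (Candida antarctica lipase B, immobilised; serine hydrolase, EC 3.1.1.3), MeOH (5 equiv), MTBE, 5 °C
Reagents that add atoms: none
Why: In this lipase‑catalysed desymmetrising transesterification (methanolysis) the chiral active site accepts only one of the two enantiotopic acetates of the mirror‑symmetric diester, so asymmetric catalysis fixes the absolute configuration as (1R,4S) with a theoretical yield of 100% and typically ≥99% ee, the mono‑ester being a poor substrate for a second cleavage.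

**Step 2**
Reactants: 2 (1R,4S)‑4‑hydroxycyclopent‑2‑en‑1‑yl acetate
Product: 3 (1R,4S)‑4‑[(tert‑butyldimethylsilyl)oxy]cyclopent‑2‑en‑1‑yl acetate
Conditions: TBSCl, imidazole, DMF, 0 °C to rt
Reagents that add atoms: tert‑butyldimethylsilyl chloride, CC(C)(C)[Si](C)(C)Cl
Why: Corey silylation of the only free hydroxyl touches no stereocentre and marks the future C4 oxygen with a base‑stable, bulky group.

**Step 3**
Reactants: 3 (1R,4S)‑4‑[(tert‑butyldimethylsilyl)oxy]cyclopent‑2‑en‑1‑yl acetate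
Product: 4 (1R,4S)‑4‑[(tert‑butyldimethylsilyl)oxy]cyclopent‑2‑en‑1‑ol
Conditions: K2CO3 (0.2 equiv), MeOH, 0 °C to rt
Reagents that add atoms: none
Why: Base‑catalysed (Zemplén‑type) transesterification cleaves the acyl–O bond with retention at carbon, and the TBS ether is inert to catalytic carbonate in methanol.

**Step 4**
Reactants: 4 (1R,4S)‑4‑[(tert‑butyldimethylsilyl)oxy]cyclopent‑2‑en‑1‑ol
Product: 5 (4S)‑4‑[(tert‑butyldimethylsilyl)oxy]cyclopent‑2‑en‑1‑one
Conditions: activated MnO2, CH2Cl2, rt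
Reagents that add atoms: none
Why: Neutral heterogeneous MnO2 allylic oxidation gives the enone without β‑elimination or racemisation, erasing the C1 carbinol centre and keeping the lipase‑defined C4 centre (S by CIP here, same spatial arrangement as 4R in the target).

**Step 5**
Reactants: 6 pentadecan‑1‑ol
Product: 7 pentadecanal
Conditions: TEMPO (10 mol %), PhI(OAc)2, CH2Cl2, rt
Reagents that add atoms: none
Why: The TEMPO/oxoammonium oxidation stops cleanly at the aldehyde and supplies fresh, acid‑free aldehyde for the aldol.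

**Step 6**
Reactants: 5 (4S)‑4‑[(tert‑butyldimethylsilyl)oxy]cyclopent‑2‑en‑1‑one; 7 pentadecanal
Product: 10 (4R,5S)‑4‑[(tert‑butyldimethylsilyl)oxy]‑5‑(1‑hydroxypentadecyl)cyclopent‑2‑en‑1‑one (4,5‑trans; both C6 epimers), via lithium dienolate 8 (not isolated), via lithium aldolate 9 (not isolated)
Conditions: LDA (commercial solution, 1.1 equiv), THF, −78 °C; then 7, −78 °C; AcOH quench at −78 °C
Reagents that add atoms: none
Why: In this kinetic α′‑deprotonation/aldol addition the C5 dienolate persists at −78 °C because loss of silyloxide would give an antiaromatic cyclopentadienone, the aldehyde adds anti to the C4 silyloxy group, and the C6 epimer mixture is irrelevant because C5 and C6 become sp2 in the next step.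

**Step 7**
Reactants: 10 (4R,5S)‑4‑[(tert‑butyldimethylsilyl)oxy]‑5‑(1‑hydroxypentadecyl)cyclopent‑2‑en‑1‑one
Product: 12 (4R,5E)‑4‑[(tert‑butyldimethylsilyl)oxy]‑5‑pentadecylidenecyclopent‑2‑en‑1‑one, via mesylate 11 (not isolated)
Conditions: MsCl (1.5 equiv), Et3N (5 equiv), CH2Cl2, −10 °C to rt
Reagents that add atoms: none
Why: Mesylation followed by E1cB elimination through the C5 enolate gives the conjugated exocyclic olefin, the E isomer (chain anti to C=O) being favoured and the minor Z isomer removed by chromatography, while C4 is untouched.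

**Step 8**
Reactants: 12 (4R,5E)‑4‑[(tert‑butyldimethylsilyl)oxy]‑5‑pentadecylidenecyclopent‑2‑en‑1‑one
Product: 13 (4R,5S)‑4‑[(tert‑butyldimethylsilyl)oxy]‑5‑hydroxy‑5‑[(1S)‑1‑hydroxypentadecyl]cyclopent‑2‑en‑1‑one
Conditions: OsO4 (4 mol %), NMO (1.2 equiv), citric acid (1 equiv), acetone/t‑BuOH/H2O, 0 °C to rt
Reagents that add atoms: osmium tetroxide, O=[Os](=O)(=O)=O (transfers both O atoms); N‑methylmorpholine N‑oxide, C[N+]1([O-])CCOCC1, and water, O (replenish the oxygen on osmium)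
Why: In this Upjohn syn‑dihydroxylation OsO4 adds suprafacially to the more electron‑rich trisubstituted exocyclic olefin rather than the cis‑disubstituted ring enone bond and from the face opposite the bulky C4‑OTBS, so face selection sets 5S (OH trans to OTBS) and E geometry plus syn addition sets 6S, while citric acid keeps the medium slightly acidic to speed turnover and suppress retro‑aldol.

**Step 9**
Reactants: 13 (4R,5S)‑4‑[(tert‑butyldimethylsilyl)oxy]‑5‑hydroxy‑5‑[(1S)‑1‑hydroxypentadecyl]cyclopent‑2‑en‑1‑one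
Product: 14 (4S,5S,9R)‑9‑[(tert‑butyldimethylsilyl)oxy]‑2,2‑dimethyl‑4‑tetradecyl‑1,3‑dioxaspiro[4.4]non‑7‑en‑6‑one (C5/C6 acetonide of 13)
Conditions: Me2C(OMe)2 (10 equiv), PPTS (10 mol %), CH2Cl2, rt
Reagents that add atoms: 2,2‑dimethoxypropane, COC(C)(C)OC
Why: Acid‑catalysed transketalisation ties the only two free hydroxyls into a five‑membered isopropylidene acetal without touching a stereocentre, PPTS being too weak to cleave the secondary TBS ether.

**Step 10**
Reactants: 14 C5/C6 acetonide TBS ether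
Product: 15 (4S,5R,9R)‑9‑hydroxy‑2,2‑dimethyl‑4‑tetradecyl‑1,3‑dioxaspiro[4.4]non‑7‑en‑6‑one (same spatial arrangement; the spiro descriptor changes only through CIP priorities)
Conditions: HF·pyridine, pyridine, THF, 0 °C to rt
Reagents that add atoms: none
Why: Fluoride‑driven Si–O cleavage under buffered, mildly acidic and anhydrous conditions frees C4‑OH with retention, avoids the alkoxide conditions that isomerise 4‑hydroxycyclopentenones, and leaves the acetonide intact.

**Step 11**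
Reactants: 15 C5/C6 acetonide C4 alcohol
Product: 16 (4S,5S,9R)‑9‑acetoxy‑2,2‑dimethyl‑4‑tetradecyl‑1,3‑dioxaspiro[4.4]non‑7‑en‑6‑one
Conditions: Ac2O, pyridine, DMAP (5 mol %), CH2Cl2, 0 °C
Reagents that add atoms: acetic anhydride, CC(=O)OC(C)=O
Why: DMAP‑catalysed O‑acylation of the only free hydroxyl proceeds with retention at C4, and β‑elimination of acetate is impossible because C5 bears no hydrogen.

**Step 12**
Reactants: 16 C5/C6 acetonide C4 acetate
Product: 17 (4R,5S)‑4‑acetoxy‑5‑hydroxy‑5‑[(1S)‑1‑hydroxypentadecyl]cyclopent‑2‑en‑1‑one (= (1R,5S)‑5‑hydroxy‑5‑[(1S)‑1‑hydroxypentadecyl]‑4‑oxocyclopent‑2‑en‑1‑yl acetate), the target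
Conditions: TFA/H2O (9:1), CH2Cl2, 0 °C; toluene azeotrope, no basic wash
Reagents that add atoms: none
Why: Acid hydrolysis of the isopropylidene acetal breaks only the ketal C–O bonds so C5 and C6 keep their configuration, the ester, enone and tertiary ketol tolerate cold aqueous TFA, and the non‑basic work‑up avoids 4‑O to 6‑O acetyl migration.

**Compound list**
1 | cis‑cyclopent‑2‑ene‑1,4‑diyl diacetate (meso, achiral) | CC(=O)O[C@H]1C=C[C@@H](OC(C)=O)C1 | starting material
2 | (1R,4S)‑4‑hydroxycyclopent‑2‑en‑1‑yl acetate | CC(=O)O[C@H]1C=C[C@@H](O)C1 | intermediate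
3 | (1R,4S)‑4‑[(tert‑butyldimethylsilyl)oxy]cyclopent‑2‑en‑1‑yl acetate | CC(=O)O[C@H]1C=C[C@@H](O[Si](C)(C)C(C)(C)C)C1 | intermediate
4 | (1R,4S)‑4‑[(tert‑butyldimethylsilyl)oxy]cyclopent‑2‑en‑1‑ol | O[C@H]1C=C[C@@H](O[Si](C)(C)C(C)(C)C)C1 | intermediate
5 | (4S)‑4‑[(tert‑butyldimethylsilyl)oxy]cyclopent‑2‑en‑1‑one | O=C1C=C[C@@H](O[Si](C)(C)C(C)(C)C)C1 | intermediate
6 | pentadecan‑1‑ol | CCCCCCCCCCCCCCCO | starting material
7 | pentadecanal | CCCCCCCCCCCCCCC=O | intermediate
8 | lithium (3R)‑3‑[(tert‑butyldimethylsilyl)oxy]cyclopenta‑1,4‑dien‑1‑olate (C5 dienolate of 5, formed in the flask) | [Li+].[O-]C1=C[C@H](O[Si](C)(C)C(C)(C)C)C=C1 | intermediate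
9 | lithium alkoxide of aldol 10 (4,5‑trans; C6 epimers, formed in the flask) | [Li+].CCCCCCCCCCCCCCC([O-])[C@@H]1C(=O)C=C[C@H]1O[Si](C)(C)C(C)(C)C | intermediate
10 | (4R,5S)‑4‑[(tert‑butyldimethylsilyl)oxy]‑5‑(1‑hydroxypentadecyl)cyclopent‑2‑en‑1‑one (4,5‑trans; C6 epimers) | CCCCCCCCCCCCCCC(O)[C@@H]1C(=O)C=C[C@H]1O[Si](C)(C)C(C)(C)C | intermediate
11 | C6 methanesulfonate of 10 (ring configuration unchanged; C6 epimers, formed in the flask) | CCCCCCCCCCCCCCC(OS(C)(=O)=O)[C@@H]1C(=O)C=C[C@H]1O[Si](C)(C)C(C)(C)C | intermediate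
12 | (4R,5E)‑4‑[(tert‑butyldimethylsilyl)oxy]‑5‑pentadecylidenecyclopent‑2‑en‑1‑one | CCCCCCCCCCCCCC/C=C1/C(=O)C=C[C@H]1O[Si](C)(C)C(C)(C)C | intermediate
13 | (4R,5S)‑4‑[(tert‑butyldimethylsilyl)oxy]‑5‑hydroxy‑5‑[(1S)‑1‑hydroxypentadecyl]cyclopent‑2‑en‑1‑one | CCCCCCCCCCCCCC[C@H](O)[C@@]1(O)C(=O)C=C[C@H]1O[Si](C)(C)C(C)(C)C | intermediate
14 | (4S,5S,9R)‑9‑[(tert‑butyldimethylsilyl)oxy]‑2,2‑dimethyl‑4‑tetradecyl‑1,3‑dioxaspiro[4.4]non‑7‑en‑6‑one | CCCCCCCCCCCCCC[C@@H]1OC(C)(C)O[C@@]12C(=O)C=C[C@H]2O[Si](C)(C)C(C)(C)C | intermediate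
15 | (4S,5R,9R)‑9‑hydroxy‑2,2‑dimethyl‑4‑tetradecyl‑1,3‑dioxaspiro[4.4]non‑7‑en‑6‑one | CCCCCCCCCCCCCC[C@@H]1OC(C)(C)O[C@@]12C(=O)C=C[C@H]2O | intermediate
16 | (4S,5S,9R)‑9‑acetoxy‑2,2‑dimethyl‑4‑tetradecyl‑1,3‑dioxaspiro[4.4]non‑7‑en‑6‑one | CCCCCCCCCCCCCC[C@@H]1OC(C)(C)O[C@@]12C(=O)C=C[C@H]2OC(C)=O | intermediate
17 | (4R,5S)‑4‑acetoxy‑5‑hydroxy‑5‑[(1S)‑1‑hydroxypentadecyl]cyclopent‑2‑en‑1‑one | CCCCCCCCCCCCCC[C@H](O)[C@@]1(O)C(=O)C=C[C@H]1OC(C)=O | target

**Totals**
Total steps: 12. Longest linear sequence: 11 (steps 1–4 and 6–12). Step 5 is a one‑step side branch.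

**Three steps most likely to fail**

Step 8. The risk is that the ring enone olefin competes with the exocyclic olefin, or that over‑oxidation occurs. The fallback takes the ring olefin out of play before osmylation and sets out from 12.
- Only the unhindered cis‑disubstituted C2=C3 bond is hydrogenated with Wilkinson's catalyst (H2, RhCl(PPh3)3, benzene/EtOH), giving the 2,3‑dihydro enone F3.
- Its sole olefin is dihydroxylated with OsO4/NMO, using the same anti‑to‑OTBS and E/syn logic, to the saturated diol F4.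
- This is protected with 2,2‑dimethoxypropane/PPTS as the saturated acetonide F5.
- TMSOTf/Et3N gives the only possible (C1–C2) trimethylsilyl enol ether F6.
- A Saegusa–Ito oxidation (Pd(OAc)2, MeCN) reinstalls C2=C3, and the route is rejoined at 14.

Step 6. The risk is proton transfer to the enolisable aldehyde, retro‑aldol, or decay of the dienolate. The fallback replaces the aldol/dehydration pair with an olefination and sets out from 5.
- Dienolate 8 is trapped at −78 °C with the fast, non‑enolisable electrophile diethyl chlorophosphite to give the diethyl phosphonite F1.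
- Air (or H2O2) oxidation converts it to the β‑ketophosphonate F2.
- A Horner–Wadsworth–Emmons reaction with aldehyde 7 under Masamune–Roush conditions (LiCl, i‑Pr2NEt, MeCN) forms the E olefin directly.
- The route is rejoined at 12, bypassing 10 and step 7.

Step 12. The risk is a sluggish acetonide next to the ketone, or acetyl loss or migration. The fallback avoids diol protection altogether by changing the order of events and sets out from 12.
- Desilylation with HF·pyridine gives the 4‑hydroxy dienone F7.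
- Ac2O/pyridine gives the 4‑acetoxy dienone F8.
- The OsO4/NMO/citric acid dihydroxylation then becomes the last step and arrives directly at 17.
- The price is a weaker facial bias from OAc than from OTBS, so the minor diastereomer has to be separated at the end.

**Further compounds**
F1 | step 6 | diethyl {(1S,5R)‑5‑[(tert‑butyldimethylsilyl)oxy]‑2‑oxocyclopent‑3‑en‑1‑yl}phosphonite | CCOP(OCC)[C@@H]1C(=O)C=C[C@H]1O[Si](C)(C)C(C)(C)C
F2 | step 6 | diethyl {(1S,5R)‑5‑[(tert‑butyldimethylsilyl)oxy]‑2‑oxocyclopent‑3‑en‑1‑yl}phosphonate | CCOP(=O)(OCC)[C@@H]1C(=O)C=C[C@H]1O[Si](C)(C)C(C)(C)C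
F3 | step 8 | (2E,3R)‑3‑[(tert‑butyldimethylsilyl)oxy]‑2‑pentadecylidenecyclopentan‑1‑one | CCCCCCCCCCCCCC/C=C1/C(=O)CC[C@H]1O[Si](C)(C)C(C)(C)C
F4 | step 8 | (2S,3R)‑3‑[(tert‑butyldimethylsilyl)oxy]‑2‑hydroxy‑2‑[(1S)‑1‑hydroxypentadecyl]cyclopentan‑1‑one | CCCCCCCCCCCCCC[C@H](O)[C@@]1(O)C(=O)CC[C@H]1O[Si](C)(C)C(C)(C)C
F5 | step 8 | (4S,5S,9R)‑9‑[(tert‑butyldimethylsilyl)oxy]‑2,2‑dimethyl‑4‑tetradecyl‑1,3‑dioxaspiro[4.4]nonan‑6‑one | CCCCCCCCCCCCCC[C@@H]1OC(C)(C)O[C@@]12C(=O)CC[C@H]2O[Si](C)(C)C(C)(C)C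
F6 | step 8 | C1–C2 trimethylsilyl enol ether of F5 | CCCCCCCCCCCCCC[C@@H]1OC(C)(C)O[C@@]12C(O[Si](C)(C)C)=CC[C@H]2O[Si](C)(C)C(C)(C)C
F7 | step 12 | (4R,5E)‑4‑hydroxy‑5‑pentadecylidenecyclopent‑2‑en‑1‑one | CCCCCCCCCCCCCC/C=C1/C(=O)C=C[C@H]1O
F8 | step 12 | (4R,5E)‑4‑acetoxy‑5‑pentadecylidenecyclopent‑2‑en‑1‑one | CCCCCCCCCCCCCC/C=C1/C(=O)C=C[C@H]1OC(C)=O
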